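## Retrosynthetic overview

- **Feature:** the central ring B carries OH on two para carbons, aryloxy on the next para pair and Br on the last pair. It is therefore the reduced, 3,6-dibrominated form of a 2,5-bis(aryloxy)-1,4-benzoquinone. Its six carbons divide into the four ring carbons of a cyclobutenone (C1–C4) and the two carbons of an aryloxyalkyne (C5, C6).
- **Ring formation:** ring B is the only ring that is built. A 3-aryloxy-4-(aryloxyethynyl)-4-hydroxycyclobutenone expands thermally from four to six members through a vinylketene, with C1–C6 as the new bond. The outer rings A and C come in intact as 4-methoxyphenol.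
- **Cyclobutenone:** it arises by 1,2-addition of lithium (4-methoxyphenoxy)acetylide (4-methoxyphenol + trichloroethylene) to 4-methoxyphenyl semisquarate (diisopropyl squarate → semisquaric acid → chloride → aryl ester).
- **Bromines:** the eight bromines go on in two directed stages. Six go on the reduced, fully O-methylated trimer: both C–H of ring B, and on each outer ring one ortho to OMe and one para to it, next to the bridging oxygen. After BBr3, one more per outer ring enters ortho to the freed OH.

Key step: step 7

Assumption: the target has no stereocentre and no stereodescriptor, and rotation about its diaryl ether bonds is taken as free, so it is achiral and nothing has to be resolved; the one stereocentre on the way (C4 of the cyclobutenone) is racemic and disappears in the key step.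

## Route

Step 1
Reactants: 1 diisopropyl squarate (3,4-diisopropoxycyclobut-3-ene-1,2-dione)
Product: 3 3-isopropoxycyclobut-3-ene-1,2-dione, via hydroxycyclobutenone 2 (not isolated)
Conditions: LiAlH(Ot-Bu)3, THF, −78 → −20 °C; then 6 M HCl, CH2Cl2, rt
Reagents that add atoms: none
Why: The bulky alkoxyaluminium hydride adds once, 1,2, to a squarate carbonyl, and acid then ionises the racemic carbinol 2 to an oxygen-stabilised allyl cation that loses isopropanol on hydrolysis, which is the standard 1,2-addition/acid hydrolysis sequence of dialkyl squarates with hydride as the nucleophile.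

Step 2
Reactants: 3 3-isopropoxycyclobut-3-ene-1,2-dione
Product: 4 semisquaric acid (3-hydroxycyclobut-3-ene-1,2-dione)
Conditions: 2 M aq HCl, THF, 50 °C; evaporation, azeotropic drying (toluene)
Reagents that add atoms: water, O
Why: Acid-catalysed hydrolysis of a vinylogous ester (addition–elimination of water at C3) gives the acid-stable vinylogous acid, which is made here because it is sold only as an analytical standard of its salt, and which is freed from the volatile by-products by evaporation.

Step 3
Reactants: 4 semisquaric acid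
Product: 5 semisquaric chloride (3-chlorocyclobut-3-ene-1,2-dione)
Conditions: (COCl)2, cat. DMF, CH2Cl2, 0 °C → rt
Reagents that add atoms: oxalyl chloride, O=C(Cl)C(=O)Cl
Why: Vilsmeier-type chlorodehydroxylation of a vinylogous carboxylic acid, the reaction that also converts squaric acid into its dichloride.

Step 4
Reactants: 5 semisquaric chloride; 6 4-methoxyphenol
Product: 7 3-(4-methoxyphenoxy)cyclobut-3-ene-1,2-dione
Conditions: 2,6-lutidine, CH2Cl2, −40 → 0 °C
Reagents that add atoms: none
Why: The phenol displaces chloride from the vinylogous acid chloride by addition–elimination (O-acylation type), and the hindered pyridine base traps HCl so that acid-promoted Friedel–Crafts C-acylation of the electron-rich ring cannot compete.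

Step 5
Reactants: 6 4-methoxyphenol; 8 trichloroethylene
Product: 10 (E)-1-[(1,2-dichlorovinyl)oxy]-4-methoxybenzene, via dichloroacetylene 9 (not isolated)
Conditions: K2CO3, DMF, 70 °C
Reagents that add atoms: none
Why: Base removes HCl from trichloroethylene and the phenoxide adds anti to the resulting dichloroacetylene, which gives the (E)-1,2-dichlorovinyl ether and is the standard first stage of the dichlorovinyl ether route to ynol ethers.

Step 6
Reactants: 10 (E)-1-[(1,2-dichlorovinyl)oxy]-4-methoxybenzene; 7 3-(4-methoxyphenoxy)cyclobut-3-ene-1,2-dione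
Product: 13 4-hydroxy-3-(4-methoxyphenoxy)-4-[(4-methoxyphenoxy)ethynyl]cyclobut-2-en-1-one (racemic), via chloroalkyne 11 (not isolated), via lithium acetylide 12 (not isolated)
Conditions: 10, n-BuLi (2.0 equiv), THF, −78 → −40 °C; cannulated into 7, THF, −78 °C; sat. aq NH4Cl at −78 °C
Reagents that add atoms: none
Why: n-BuLi removes HCl from 10 and then exchanges the alkynyl chlorine of 11 for lithium, and the hard acetylide 12 adds 1,2 to the carbonyl next to the aryloxy carbon because the other carbonyl is deactivated as the C=O of a vinylogous ester, as is established for alkyl semisquarates (attack at the other carbonyl would end in the 2,6-quinone); the new carbinol centre forms racemic and is erased in step 7.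

Step 7
Reactants: 13 4-hydroxy-3-(4-methoxyphenoxy)-4-[(4-methoxyphenoxy)ethynyl]cyclobut-2-en-1-one
Product: 16 2,5-bis(4-methoxyphenoxy)-1,4-benzoquinone, via vinylketene 14 (not isolated), via ring diradical 15 (not isolated)
Conditions: toluene (0.01 M, degassed), 110 °C
Reagents that add atoms: none
Why: Heating breaks the C1–C4 bond of 13 in a conrotatory 4π electrocyclic opening in which the donor hydroxyl turns outward, so that vinylketene 14 forms as the Z isomer with the alkyne beside the ketene. The ketene carbon C1 then bonds to C6, the alkyne carbon that bears the aryloxy group (6-endo-dig closure of ring B, the enyne–ketene relative of the Myers–Saito cyclisation), to give the aromatic σ,π-diradical 15, and transfer of the hydroxyl hydrogen to the aryl radical centre C5 ends at quinone 16. The closest known reaction type is the Moore rearrangement of 4-alkynyl-4-hydroxycyclobutenones made from squarate and semisquarate esters, applied here to an alkyne with an aryloxy terminus. No stereocentre is formed, the only one of 13 is lost, and the 2,5-pattern needs no selection because the aryloxy groups sit on C3 and C6, which become para in the ring. The selectivity that is needed is six-ring closure at C6 over 5-exo-dig closure at C5, which would end in a 2-(aryloxymethylene)cyclopent-4-ene-1,3-dione and which the ynol ether polarity (nucleophilic C5, oxygen-stabilised C6) could assist. In favour of C6 are the small divalent oxygen at the terminus, the poor stabilisation of a bent α-oxygenated vinyl radical compared with the phenyl-, ester- and silyl-substituted ones known to divert this reaction, the gain when the oxygen-bearing sp carbon becomes an arene carbon ortho to the phenoxyl oxygen of 15, the weaker donor strength of aryloxy compared with alkoxy, and the non-polar solvent, which disfavours a charge-separated closure.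

Step 8
Reactants: 16 2,5-bis(4-methoxyphenoxy)-1,4-benzoquinone
Product: 18 1,4-dimethoxy-2,5-bis(4-methoxyphenoxy)benzene, via hydroquinone 17 (not isolated)
Conditions: Na2S2O4, cat. Bu4NBr, THF–H2O, rt; then aq KOH, Me2SO4, rt, N2
Reagents that add atoms: dimethyl sulfate, COS(=O)(=O)OC
Why: One-pot reductive methylation of a quinone, in which dithionite reduces 16 before base is added (so its vinylogous aryl ester is not hydrolysed) and Williamson O-methylation then fixes ring B as an arene, which turns the bridging oxygens into true aryl ether donors and shields ring B from oxidation by bromine.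

Step 9
Reactants: 18 1,4-dimethoxy-2,5-bis(4-methoxyphenoxy)benzene
Product: 19 1,4-dibromo-2,5-bis(2,5-dibromo-4-methoxyphenoxy)-3,6-dimethoxybenzene
Conditions: Br2 (6.5 equiv), AcOH–CH2Cl2, 0 °C → rt, dark
Reagents that add atoms: bromine, BrBr
Why: In this electrophilic aromatic bromination the 1,2,4,5-tetraoxygenated ring B takes bromine at both free positions, and each outer 1,4-dioxygenated ring follows the 1,4-dimethoxybenzene → 2,5-dibromide pattern (C5' ortho to OMe, then C2' para to that bromine and ortho to the bridging oxygen), because the other site next to OMe is meta to bromine and would force the methoxy group out of conjugation.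

Step 10
Reactants: 19 1,4-dibromo-2,5-bis(2,5-dibromo-4-methoxyphenoxy)-3,6-dimethoxybenzene
Product: 20 2,5-dibromo-3,6-bis(2,5-dibromo-4-hydroxyphenoxy)benzene-1,4-diol
Conditions: BBr3 (8 equiv), CH2Cl2, −78 °C → rt; then degassed H2O
Reagents that add atoms: none
Why: In this Lewis acid ether cleavage BBr3 removes all four methyl groups by bromide attack at methyl and gives the tetraphenol, while diaryl ether C–O bonds and aryl bromides are inert to it.

Step 11
Reactants: 20 2,5-dibromo-3,6-bis(2,5-dibromo-4-hydroxyphenoxy)benzene-1,4-diol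
Product: 22 2,5-dibromo-3,6-bis(2,3,5-tribromo-4-hydroxyphenoxy)benzene-1,4-diol (target), via octabromoquinone 21 (not isolated)
Conditions: Br2 (3.1 equiv), AcOH, rt; then aq Na2S2O4
Reagents that add atoms: bromine, BrBr
Why: In this phenol-directed electrophilic bromination each outer ring has only C3' free ortho to its OH while C6'–H is meta to it, so one bromine enters per ring, and the third equivalent oxidises ring B to quinone 21, which the dithionite work-up returns to the hydroquinone.

## Compound list

1 | diisopropyl squarate | CC(C)OC1=C(OC(C)C)C(=O)C1=O | starting material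
2 | 4-hydroxy-2,3-diisopropoxycyclobut-2-en-1-one (racemic) | CC(C)OC1=C(OC(C)C)C(O)C1=O | intermediate
3 | 3-isopropoxycyclobut-3-ene-1,2-dione | CC(C)OC1=CC(=O)C1=O | intermediate
4 | semisquaric acid | O=C1C=C(O)C1=O | intermediate
5 | 3-chlorocyclobut-3-ene-1,2-dione | O=C1C=C(Cl)C1=O | intermediate
6 | 4-methoxyphenol | COc1ccc(O)cc1 | starting material
7 | 3-(4-methoxyphenoxy)cyclobut-3-ene-1,2-dione | O=C1C=C(Oc2ccc(OC)cc2)C1=O | intermediate
8 | trichloroethylene | ClC=C(Cl)Cl | starting material
9 | dichloroacetylene | ClC#CCl | intermediate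
10 | (E)-1-[(1,2-dichlorovinyl)oxy]-4-methoxybenzene | COc1ccc(O/C(Cl)=C\Cl)cc1 | intermediate
11 | 1-[(chloroethynyl)oxy]-4-methoxybenzene | COc1ccc(OC#CCl)cc1 | intermediate
12 | lithium (4-methoxyphenoxy)acetylide | [Li]C#COc1ccc(OC)cc1 | intermediate
13 | 4-hydroxy-3-(4-methoxyphenoxy)-4-[(4-methoxyphenoxy)ethynyl]cyclobut-2-en-1-one (racemic) | O=C1C=C(Oc2ccc(OC)cc2)C1(O)C#COc1ccc(OC)cc1 | intermediate
14 | (Z)-4-hydroxy-3,6-bis(4-methoxyphenoxy)hexa-1,3-dien-5-yn-1-one | O=C=C/C(Oc1ccc(OC)cc1)=C(\C#COc1ccc(OC)cc1)O | intermediate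
15 | 4-hydroxy-2,5-bis(4-methoxyphenoxy)phenoxyl-3-yl diradical | [O]c1cc(Oc2ccc(OC)cc2)c(O)[c]c1Oc1ccc(OC)cc1 | intermediate
16 | 2,5-bis(4-methoxyphenoxy)-1,4-benzoquinone | O=C1C=C(Oc2ccc(OC)cc2)C(=O)C=C1Oc1ccc(OC)cc1 | intermediate
17 | 2,5-bis(4-methoxyphenoxy)benzene-1,4-diol | Oc1cc(Oc2ccc(OC)cc2)c(O)cc1Oc1ccc(OC)cc1 | intermediate
18 | 1,4-dimethoxy-2,5-bis(4-methoxyphenoxy)benzene | COc1cc(Oc2ccc(OC)cc2)c(OC)cc1Oc1ccc(OC)cc1 | intermediate
19 | 1,4-dibromo-2,5-bis(2,5-dibromo-4-methoxyphenoxy)-3,6-dimethoxybenzene | COc1c(Br)c(Oc2cc(Br)c(OC)cc2Br)c(OC)c(Br)c1Oc1cc(Br)c(OC)cc1Br | intermediate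
20 | 2,5-dibromo-3,6-bis(2,5-dibromo-4-hydroxyphenoxy)benzene-1,4-diol | Oc1c(Br)c(Oc2cc(Br)c(O)cc2Br)c(O)c(Br)c1Oc1cc(Br)c(O)cc1Br | intermediate
21 | 2,5-dibromo-3,6-bis(2,3,5-tribromo-4-hydroxyphenoxy)-1,4-benzoquinone | O=C1C(Br)=C(Oc2cc(Br)c(O)c(Br)c2Br)C(=O)C(Br)=C1Oc1cc(Br)c(O)c(Br)c1Br | intermediate
22 | 2,5-dibromo-3,6-bis(2,3,5-tribromo-4-hydroxyphenoxy)benzene-1,4-diol | Oc1c(Br)cc(Oc2c(O)c(Br)c(Oc3cc(Br)c(O)c(Br)c3Br)c(O)c2Br)c(Br)c1Br | target

## Step count and risks

Total step count: 11. Longest linear sequence: 10 (steps 1–4 and 6–11).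

**Risk 1, step 7.**
- What may go wrong: the vinylketene may close at the inner alkyne carbon C5 to a five-membered ring, or it may be lost by oligomerisation of the ketene and ynol ether before it closes.
- Fallback (sets out from 6, comes back at 19): ring B is bought instead of built.
  - Two equivalents of 6 with K2CO3 in DMF replace the 2- and 5-bromines of tetrabromo-1,4-benzoquinone (bromanil) by addition–elimination. This is the known 2,5-selective disubstitution of tetrahaloquinones by phenoxides, and it gives 2,5-dibromo-3,6-bis(4-methoxyphenoxy)-1,4-benzoquinone F1.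
  - Reductive methylation as in step 8 leads through 2,5-dibromo-3,6-bis(4-methoxyphenoxy)benzene-1,4-diol F2 to 1,4-dibromo-2,5-dimethoxy-3,6-bis(4-methoxyphenoxy)benzene F3.
  - Bromination of the outer rings as in step 9, with four equivalents of Br2, gives 19.

**Risk 2, step 6.**
- What may go wrong: the acetylide may expel the aryloxide by addition–elimination at C3 of the activated aryl ester, residual n-BuLi may attack the dione, or the acetylide may decay before the 1,2-addition.
- Fallback (sets out from 3 and 10, comes back at 18): the second diaryl ether is made late by copper chemistry, so the electrophile can be the robust alkyl ester.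
  - Acetylide 12, made from 10 as before, is added to 3 to give 4-hydroxy-3-isopropoxy-4-[(4-methoxyphenoxy)ethynyl]cyclobut-2-en-1-one F4.
  - Thermolysis as in step 7 passes through (Z)-4-hydroxy-3-isopropoxy-6-(4-methoxyphenoxy)hexa-1,3-dien-5-yn-1-one F5 and the 4-hydroxy-5-isopropoxy-2-(4-methoxyphenoxy)phenoxyl-3-yl diradical F6 to 2-isopropoxy-5-(4-methoxyphenoxy)-1,4-benzoquinone F7.
  - Reductive methylation as in step 8 leads through 2-isopropoxy-5-(4-methoxyphenoxy)benzene-1,4-diol F8 to 1-isopropoxy-2,5-dimethoxy-4-(4-methoxyphenoxy)benzene F9.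
  - BCl3 (CH2Cl2, −78 → 0 °C) cleaves the isopropyl aryl ether in preference to the methyl ethers and gives 2,5-dimethoxy-4-(4-methoxyphenoxy)phenol F10.
  - Chan–Lam O-arylation with 4-methoxyphenylboronic acid (Cu(OAc)2, pyridine, 4 Å sieves, CH2Cl2, air) gives 18.

**Risk 3, step 9.**
- What may go wrong: site selectivity may be poor in the second bromination of each outer ring (entry at C3' next to OMe instead of C2'), or bromine may oxidatively demethylate ring B.
- Fallback (sets out from 18, comes back at 22): every bromine is placed where the ring offers no choice.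
  - BBr3 converts 18 into 2,5-bis(4-hydroxyphenoxy)benzene-1,4-diol F11.
  - Br2 (seven equivalents, AcOH) oxidises ring B, dibrominates each outer ring ortho to OH and brominates both vinylogous-ester C–H positions of the quinone. The product is 2,5-dibromo-3,6-bis(3,5-dibromo-4-hydroxyphenoxy)-1,4-benzoquinone F12.
  - Na2S2O4 and then Me2SO4/K2CO3 in acetone lead through 2,5-dibromo-3,6-bis(3,5-dibromo-4-hydroxyphenoxy)benzene-1,4-diol F13 to 1,4-dibromo-2,5-bis(3,5-dibromo-4-methoxyphenoxy)-3,6-dimethoxybenzene F14.
  - In F14 the two remaining positions of each outer ring are equivalent. Br2 with catalytic FeBr3 therefore puts one bromine on each ring, and the last position is strongly deactivated afterwards. This gives 1,4-dibromo-2,5-dimethoxy-3,6-bis(2,3,5-tribromo-4-methoxyphenoxy)benzene F15.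
  - BBr3 as in step 10 then gives 22.

## Further compounds

F1 | step 7 | 2,5-dibromo-3,6-bis(4-methoxyphenoxy)-1,4-benzoquinone | O=C1C(Br)=C(Oc2ccc(OC)cc2)C(=O)C(Br)=C1Oc1ccc(OC)cc1
F2 | step 7 | 2,5-dibromo-3,6-bis(4-methoxyphenoxy)benzene-1,4-diol | Oc1c(Br)c(Oc2ccc(OC)cc2)c(O)c(Br)c1Oc1ccc(OC)cc1
F3 | step 7 | 1,4-dibromo-2,5-dimethoxy-3,6-bis(4-methoxyphenoxy)benzene | COc1c(Br)c(Oc2ccc(OC)cc2)c(OC)c(Br)c1Oc1ccc(OC)cc1
F4 | step 6 | 4-hydroxy-3-isopropoxy-4-[(4-methoxyphenoxy)ethynyl]cyclobut-2-en-1-one (racemic) | O=C1C=C(OC(C)C)C1(O)C#COc1ccc(OC)cc1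
F5 | step 6 | (Z)-4-hydroxy-3-isopropoxy-6-(4-methoxyphenoxy)hexa-1,3-dien-5-yn-1-one | O=C=C/C(OC(C)C)=C(\C#COc1ccc(OC)cc1)O
F6 | step 6 | 4-hydroxy-5-isopropoxy-2-(4-methoxyphenoxy)phenoxyl-3-yl diradical | [O]c1cc(OC(C)C)c(O)[c]c1Oc1ccc(OC)cc1
F7 | step 6 | 2-isopropoxy-5-(4-methoxyphenoxy)-1,4-benzoquinone | O=C1C=C(OC(C)C)C(=O)C=C1Oc1ccc(OC)cc1
F8 | step 6 | 2-isopropoxy-5-(4-methoxyphenoxy)benzene-1,4-diol | Oc1cc(OC(C)C)c(O)cc1Oc1ccc(OC)cc1
F9 | step 6 | 1-isopropoxy-2,5-dimethoxy-4-(4-methoxyphenoxy)benzene | COc1cc(OC(C)C)c(OC)cc1Oc1ccc(OC)cc1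
F10 | step 6 | 2,5-dimethoxy-4-(4-methoxyphenoxy)phenol | COc1cc(O)c(OC)cc1Oc1ccc(OC)cc1
F11 | step 9 | 2,5-bis(4-hydroxyphenoxy)benzene-1,4-diol | Oc1ccc(Oc2cc(O)c(Oc3ccc(O)cc3)cc2O)cc1
F12 | step 9 | 2,5-dibromo-3,6-bis(3,5-dibromo-4-hydroxyphenoxy)-1,4-benzoquinone | O=C1C(Br)=C(Oc2cc(Br)c(O)c(Br)c2)C(=O)C(Br)=C1Oc1cc(Br)c(O)c(Br)c1
F13 | step 9 | 2,5-dibromo-3,6-bis(3,5-dibromo-4-hydroxyphenoxy)benzene-1,4-diol | Oc1c(Br)c(Oc2cc(Br)c(O)c(Br)c2)c(O)c(Br)c1Oc1cc(Br)c(O)c(Br)c1
F14 | step 9 | 1,4-dibromo-2,5-bis(3,5-dibromo-4-methoxyphenoxy)-3,6-dimethoxybenzene | COc1c(Br)c(Oc2cc(Br)c(OC)c(Br)c2)c(OC)c(Br)c1Oc1cc(Br)c(OC)c(Br)c1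
F15 | step 9 | 1,4-dibromo-2,5-dimethoxy-3,6-bis(2,3,5-tribromo-4-methoxyphenoxy)benzene | COc1c(Br)c(Oc2cc(Br)c(OC)c(Br)c2Br)c(OC)c(Br)c1Oc1cc(Br)c(OC)c(Br)c1Br
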